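**Plan**
1. Numbering: the upper mesquitol unit has rings A, B, C with flavan numbers, and the lower (+)-catechin unit has rings D, E, F. After removal of the protecting groups, ring C is cut at C4a–C4 and at C2–C3 in one retro-[4+2] (oxa-Povarov) operation.
2. This leaves the cationic 2-oxadiene C4a=C8a–O1(+)=C2H–ring B, stored as acetal ester 5 (from pyrogallol and 3,4-bis(benzyloxy)benzaldehyde). It also leaves the two-carbon piece C3=C4, carried as (E)-enol acetate 13 on C8 of ring D (from (+)-catechin).
3. Enabling feature: O1 sits on ring A between the oxygen-bearing C8 and the free C4a, which is para to O7, so ring A can close only at C4a. C2 is an aldehyde-level carbon between O1 and catechol ring B. C4 carries the phloroglucinol-type ring D, which stabilises a C4 cation and makes C3 the nucleophilic end of C3=C4.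
4. Forward: rings D, E, F come intact from catechin (perbenzylation, C8 formylation, boron-Wittig, copper acetoxylation). Rings A and B are joined through O1–C2 as an acetal ester. Ring C forms last, in the union, and deacetylation and hydrogenolysis follow.
5. Stereochemistry: the lower C2/C3 come from (+)-catechin. The upper C2, C3, C4 are all set in step 8. The all-trans relation comes from the E alkene, the endo approach and acetoxy participation, and the absolute sense comes from a chiral counteranion. Any leakage gives diastereomers that can be separated.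

Key step: step 8

Assumption: the sense of induction of the chiral acid in step 8 cannot be derived from precedent. The acid is used as the enantiomer that a first trial shows to be the matched one for the (2R,3S,4S) series.

**Step 1**
Reactants: 1 pyrogallol
Product: 2 2,2-diphenyl-1,3-benzodioxol-4-ol
Conditions: Ph2CCl2 (1.1 equiv), neat, 160 °C
Reagents that add atoms: dichlorodiphenylmethane, ClC(Cl)(c1ccccc1)c1ccccc1
Why: Ketalisation of a catechol pair with a gem-dichloride; the two vicinal OH pairs of pyrogallol are equivalent, so one ketal should form, and it leaves free exactly the OH that becomes O1.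

**Step 2**
Reactants: 3 3,4-bis(benzyloxy)benzaldehyde; 2 2,2-diphenyl-1,3-benzodioxol-4-ol
Product: 5 [3,4-bis(benzyloxy)phenyl][(2,2-diphenyl-1,3-benzodioxol-4-yl)oxy]methyl pivalate (racemic), via alpha-chlorobenzyl pivalate 4 (not isolated)
Conditions: 3, PivCl (1.05 equiv), ZnCl2 (2 mol %), CH2Cl2, 0 °C to rt; then 2, iPr2NEt, CH2Cl2, −20 to 0 °C
Reagents that add atoms: pivaloyl chloride, CC(C)(C)C(=O)Cl
Why: ZnCl2-catalysed addition of the acid chloride across the aldehyde C=O gives 4, whose ionisable benzylic chloride is displaced by the phenol oxygen of 2 as in the O-alkylation of phenols with acyloxyalkyl halides or 3-halophthalides, the bulky pivaloyl group disfavouring attack at the ester carbonyl; the new stereocentre is racemic and is erased in step 8.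

**Step 3**
Reactants: 6 (+)-catechin
Product: 7 (2R,3S)-5,7,3',4'-tetra-O-benzylcatechin
Conditions: BnBr (4.4 equiv), K2CO3, DMF, 0 °C to rt
Reagents that add atoms: benzyl bromide, BrCc1ccccc1
Why: Williamson etherification in which K2CO3 deprotonates only the four phenols, and the mild temperature keeps C2 from epimerising.

**Step 4**
Reactants: 7 (2R,3S)-5,7,3',4'-tetra-O-benzylcatechin
Product: 8 (2R,3S)-3,5,7,3',4'-penta-O-benzylcatechin
Conditions: NaH, BnBr, DMF, 0 °C to rt
Reagents that add atoms: benzyl bromide, BrCc1ccccc1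
Why: Williamson etherification of the remaining secondary alcohol, which removes the last nucleophilic OH before the cationic chemistry.

**Step 5**
Reactants: 8 (2R,3S)-3,5,7,3',4'-penta-O-benzylcatechin
Product: 10 (2R,3S)-3,5,7,3',4'-penta-O-benzyl-8-formylcatechin, via C8 iminium chloride 9 (not isolated)
Conditions: POCl3, DMF, 0 to 60 °C; then H2O
Reagents that add atoms: N,N-dimethylformamide, CN(C)C=O; water, O
Why: Vilsmeier-Haack formylation of the trialkoxy ring D, expected at C8 as in the bromination of benzylated flavan-3-ols, because C6 lies between two benzyloxy groups while C8 adjoins the tied-back O1.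

**Step 6**
Reactants: 10 (2R,3S)-3,5,7,3',4'-penta-O-benzyl-8-formylcatechin
Product: 12 (2R,3S)-3,5,7,3',4'-penta-O-benzyl-8-[(E)-2-(4,4,5,5-tetramethyl-1,3,2-dioxaborolan-2-yl)vinyl]catechin, via lithium alkoxide adduct 11 (not isolated)
Conditions: CH2(Bpin)2, LiTMP, THF, 0 °C; then 10, −78 °C to rt
Reagents that add atoms: bis(4,4,5,5-tetramethyl-1,3,2-dioxaborolan-2-yl)methane, CC1(C)OB(CB2OC(C)(C)C(C)(C)O2)OC1(C)C
Why: Boron-Wittig olefination, in which the lithiated geminal bis(boronate) adds to the aldehyde and syn B–O elimination from 11 should give the E alkenyl boronate.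

**Step 7**
Reactants: 12 (2R,3S)-3,5,7,3',4'-penta-O-benzyl-8-[(E)-2-(4,4,5,5-tetramethyl-1,3,2-dioxaborolan-2-yl)vinyl]catechin
Product: 13 (2R,3S)-8-[(E)-2-acetoxyvinyl]-3,5,7,3',4'-penta-O-benzylcatechin
Conditions: Cu(OAc)2 (2.2 equiv), Et3N, 4 Å MS, MeCN, rt, Ar
Reagents that add atoms: copper diacetate, CC(=O)[O-].CC(=O)[O-].[Cu+2]
Why: Chan-Evans-Lam type C–O coupling of an alkenyl boronate with carboxylate, in which transmetalation to divalent copper and reductive elimination from trivalent copper both proceed with retention, so the E geometry is kept.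

**Step 8**
Reactants: 5 [3,4-bis(benzyloxy)phenyl][(2,2-diphenyl-1,3-benzodioxol-4-yl)oxy]methyl pivalate; 13 (2R,3S)-8-[(E)-2-acetoxyvinyl]-3,5,7,3',4'-penta-O-benzylcatechin
Product: 16 (2R,3S,4S)-3-O-acetyl-3',4'-di-O-benzyl-7,8-O-(diphenylmethylene)mesquitol-(4α→8)-(2R,3S)-3,5,7,3',4'-penta-O-benzylcatechin, via aryl oxocarbenium ion 14 (not isolated), via C4 benzylic cation 15 (not isolated)
Conditions: 3,3'-bis(2,4,6-triisopropylphenyl)-1,1'-binaphthyl-2,2'-diyl N-(trifluoromethylsulfonyl)phosphoramide (C51H57F3NO5PS, 10 mol %, the enantiomer that delivers the (2R,3S,4S) upper unit), 4 Å MS, toluene/CH2Cl2, −60 °C, slow addition of 5 (1.3 equiv)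
Reagents that add atoms: none
Why: Proposed new method: the chiral acid protonates the pivalate of 5, which is the better nucleofuge and the poorer donor of the two acetal oxygens, so that only the ring A aryl oxocarbenium ion 14 forms, paired with the chiral phosphoramidate anion; C3 of 13 then adds to C2 (Prins-type step) to give the ring D stabilised C4 cation 15, and C4a of ring A attacks C4 and hands its proton back to the catalyst. The closest known reaction type is the oxa-Povarov reaction (SnCl4-promoted formal [4+2] cycloaddition of aryl 2-oxadiene oxocarbenium ions with styrenes and beta-methylstyrenes to 2,4-cis and all-trans chromans), and the counteranion control is borrowed from chiral Brønsted acid catalysed Povarov reactions and additions to oxocarbenium ion pairs, so that the beta-acyloxystyrene partner and the catalyst control are the new elements. Ring C closes as a formal inverse-demand [4+2] annulation, in stepwise terms a six-membered Friedel-Crafts cycloalkylation with the aromatic C4a–C8a bond inside the new ring (6-endo at the arene) through a chair-like transition state. The absolute sense at C2 and C3 is set by the face of 14 that the chiral anion leaves open, their trans relation by the endo approach of ring D over the E-configured cation (outside aryl at C2 cis to endo aryl at C4), and C4 becomes trans to C3 through the E alkene geometry if the addition is concerted or through equatorial closure anti to the participating C3 acetoxy group (1,3-dioxolan-2-ylium form of 15) if it is stepwise. The step needs C3 and not C4 as the nucleophilic carbon, which the three oxygen donors of ring D, the acyl-damped enol oxygen and the shielding of C4 by two ortho substituents secure, and it needs closure at one ring A carbon, which is secured because C8 is occupied and C4a, para to O7, is the only free position ortho to O1. The two all-trans products that differ in the attacked face are diastereomers because the catechin unit is enantiopure, so that any leakage of facial control is removed by chromatography and not carried on as an enantiomer.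

**Step 9**
Reactants: 16 (2R,3S,4S)-3-O-acetyl-3',4'-di-O-benzyl-7,8-O-(diphenylmethylene)mesquitol-(4α→8)-penta-O-benzylcatechin
Product: 17 (2R,3S,4S)-3',4'-di-O-benzyl-7,8-O-(diphenylmethylene)mesquitol-(4α→8)-(2R,3S)-3,5,7,3',4'-penta-O-benzylcatechin
Conditions: K2CO3 (cat.), MeOH/THF, rt
Reagents that add atoms: none
Why: Base-catalysed transesterification removes the only ester and leaves benzyl ethers, the ketal and all stereocentres untouched.

**Step 10**
Reactants: 17 (2R,3S,4S)-3',4'-di-O-benzyl-7,8-O-(diphenylmethylene)mesquitol-(4α→8)-penta-O-benzylcatechin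
Product: 18 (+)-mesquitol-(4α→8)-(+)-catechin (CNP0231186.1)
Conditions: H2 (1 atm), Pd(OH)2/C, THF/MeOH/H2O, rt
Reagents that add atoms: none
Why: Global hydrogenolysis of seven benzyl ethers and the diphenylmethylene ketal under neutral conditions, as used for benzylated proanthocyanidins, which spares the acid-sensitive C4–C8 bond and the ring C and ring F ethers.

**Compound list**
1 | pyrogallol | Oc1cccc(O)c1O | starting material
2 | 2,2-diphenyl-1,3-benzodioxol-4-ol | Oc1cccc2OC(c3ccccc3)(c3ccccc3)Oc12 | intermediate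
3 | 3,4-bis(benzyloxy)benzaldehyde | O=Cc1ccc(OCc2ccccc2)c(OCc2ccccc2)c1 | starting material
4 | chloro[3,4-bis(benzyloxy)phenyl]methyl pivalate (racemic, not isolated) | CC(C)(C)C(=O)OC(Cl)c1ccc(OCc2ccccc2)c(OCc2ccccc2)c1 | intermediate
5 | [3,4-bis(benzyloxy)phenyl][(2,2-diphenyl-1,3-benzodioxol-4-yl)oxy]methyl pivalate (racemic) | CC(C)(C)C(=O)OC(Oc1cccc2OC(c3ccccc3)(c3ccccc3)Oc12)c1ccc(OCc2ccccc2)c(OCc2ccccc2)c1 | intermediate
6 | (+)-catechin, (2R,3S) | Oc1cc(O)c2c(c1)O[C@H](c1ccc(O)c(O)c1)[C@@H](O)C2 | starting material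
7 | (2R,3S)-5,7,3',4'-tetra-O-benzylcatechin | c1c(OCc2ccccc2)cc(OCc2ccccc2)c2c1O[C@H](c1ccc(OCc3ccccc3)c(OCc3ccccc3)c1)[C@@H](O)C2 | intermediate
8 | (2R,3S)-3,5,7,3',4'-penta-O-benzylcatechin | c1c(OCc2ccccc2)cc(OCc2ccccc2)c2c1O[C@H](c1ccc(OCc3ccccc3)c(OCc3ccccc3)c1)[C@@H](OCc1ccccc1)C2 | intermediate
9 | C8 dimethyliminium chloride of 8 (not isolated) | C[N+](C)=Cc1c(OCc2ccccc2)cc(OCc2ccccc2)c2c1O[C@H](c1ccc(OCc3ccccc3)c(OCc3ccccc3)c1)[C@@H](OCc1ccccc1)C2.[Cl-] | intermediate
10 | (2R,3S)-3,5,7,3',4'-penta-O-benzyl-8-formylcatechin | O=Cc1c(OCc2ccccc2)cc(OCc2ccccc2)c2c1O[C@H](c1ccc(OCc3ccccc3)c(OCc3ccccc3)c1)[C@@H](OCc1ccccc1)C2 | intermediate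
11 | lithium alkoxide adduct of 10 with lithiated bis(pinacolboryl)methane (carbinol centre undefined, not isolated) | [Li+].[O-]C(C(B1OC(C)(C)C(C)(C)O1)B1OC(C)(C)C(C)(C)O1)c1c(OCc2ccccc2)cc(OCc2ccccc2)c2c1O[C@H](c1ccc(OCc3ccccc3)c(OCc3ccccc3)c1)[C@@H](OCc1ccccc1)C2 | intermediate
12 | (2R,3S)-penta-O-benzyl-8-[(E)-2-(pinacolboryl)vinyl]catechin | CC1(C)OB(/C=C/c2c(OCc3ccccc3)cc(OCc3ccccc3)c3c2O[C@H](c2ccc(OCc4ccccc4)c(OCc4ccccc4)c2)[C@@H](OCc2ccccc2)C3)OC1(C)C | intermediate
13 | (2R,3S)-8-[(E)-2-acetoxyvinyl]-penta-O-benzylcatechin | CC(=O)O/C=C/c1c(OCc2ccccc2)cc(OCc2ccccc2)c2c1O[C@H](c1ccc(OCc3ccccc3)c(OCc3ccccc3)c1)[C@@H](OCc1ccccc1)C2 | intermediate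
14 | (E)-[3,4-bis(benzyloxy)benzylidene](2,2-diphenyl-1,3-benzodioxol-4-yl)oxonium, ion pair with the catalyst anion (not isolated) | C(c1ccccc1)Oc1ccc(/C=[O+]/c2cccc3OC(c4ccccc4)(c4ccccc4)Oc23)cc1OCc1ccccc1 | intermediate
15 | C4 benzylic cation after C2–C3 bond formation, ion pair with the catalyst anion (not isolated) | C(c1ccccc1)Oc1ccc([C@@H](Oc2cccc3OC(c4ccccc4)(c4ccccc4)Oc23)[C@@H](OC(C)=O)[CH+]c2c(OCc3ccccc3)cc(OCc3ccccc3)c3c2O[C@H](c2ccc(OCc4ccccc4)c(OCc4ccccc4)c2)[C@@H](OCc2ccccc2)C3)cc1OCc1ccccc1 | intermediate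
16 | (2R,3S,4S)-3-O-acetyl-3',4'-di-O-benzyl-7,8-O-(diphenylmethylene)mesquitol-(4α→8)-penta-O-benzylcatechin | C(c1ccccc1)Oc1ccc([C@H]2Oc3c(ccc4OC(c5ccccc5)(c5ccccc5)Oc34)[C@@H](c6c(OCc7ccccc7)cc(OCc7ccccc7)c7c6O[C@H](c6ccc(OCc8ccccc8)c(OCc8ccccc8)c6)[C@@H](OCc6ccccc6)C7)[C@@H]2OC(C)=O)cc1OCc1ccccc1 | intermediate
17 | (2R,3S,4S)-3',4'-di-O-benzyl-7,8-O-(diphenylmethylene)mesquitol-(4α→8)-penta-O-benzylcatechin | C(c1ccccc1)Oc1ccc([C@H]2Oc3c(ccc4OC(c5ccccc5)(c5ccccc5)Oc34)[C@@H](c6c(OCc7ccccc7)cc(OCc7ccccc7)c7c6O[C@H](c6ccc(OCc8ccccc8)c(OCc8ccccc8)c6)[C@@H](OCc6ccccc6)C7)[C@@H]2O)cc1OCc1ccccc1 | intermediate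
18 | (+)-mesquitol-(4α→8)-(+)-catechin, upper unit (2R,3S,4S), lower unit (2R,3S) | Oc1ccc([C@H]2Oc3c(ccc(O)c3O)[C@@H](c3c(O)cc(O)c4c3O[C@H](c3ccc(O)c(O)c3)[C@@H](O)C4)[C@@H]2O)cc1O | target

**Totals**
Total step count: 10. Longest linear sequence: 8 steps (6 to 18, steps 3 to 10).

**Steps most likely to fail**

Step 8. Possible failures are poor facial selectivity of the ion pair, cationic oligomerisation of the enol acetate, and capture of the C4 cation by pivalic acid before ring closure.
- The fallback uses known chemistry. It sets out from 10 and 2 and comes back at 17.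
- Claisen-Schmidt condensation of 10 with commercial 3,4-bis(benzyloxy)acetophenone (KOH, EtOH/THF) should give the chalcone (E)-1-[3,4-bis(benzyloxy)phenyl]-3-(penta-O-benzylcatechin-8-yl)prop-2-en-1-one F1.
- Phenol 2 then adds through its free ortho carbon in an acid-catalysed Friedel-Crafts conjugate addition, followed by cyclodehydration (BF3·OEt2, 4 Å MS, CH2Cl2). This should give the 2,4-diaryl-4H-chromene as two C4 epimers.
- The epimers are diastereomers, and separation leaves the (4S)-flav-2-ene F2.
- Hydroboration (BH3·SMe2, THF) from the face anti to ring D, then oxidation (NaOH, H2O2), places H at C2 and OH at C3 on the same face and so leads to all-trans 17.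

Step 2. Possible failures are incomplete addition of the acid chloride to the electron-rich aldehyde, and acyl transfer to the phenol instead of O-alkylation.
- The fallback sets out from 2 and comes back at 5.
- Williamson etherification of 2 with commercial 3,4-bis(benzyloxy)benzyl chloride (K2CO3, DMF) should give 4-{[3,4-bis(benzyloxy)benzyl]oxy}-2,2-diphenyl-1,3-benzodioxole F3.
- The dialkoxybenzylic CH2 of F3 is then oxidised by hydride abstraction with DDQ in the presence of pivalic acid (4 Å MS, CH2Cl2, 0 °C). The oxocarbenium ion is trapped as the acetal ester 5.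

Step 7. Possible failures are protodeboronation, oxidative homocoupling of the alkenyl boronate, and oxidation of the electron-rich styrene by divalent copper.
- The fallback sets out from 10 and comes back at 13.
- Wittig methoxymethylenation (Ph3P(CH2OMe)Cl, KOtBu, THF) should give the enol methyl ether 8-(2-methoxyvinyl)-penta-O-benzylcatechin F4 as an E/Z mixture.
- Mild acid hydrolysis (HCO2H, CH2Cl2/H2O) gives the arylacetaldehyde (penta-O-benzylcatechin-8-yl)acetaldehyde F5.
- Enol acetylation (Ac2O, Et3N, DMAP) gives the enol acetate, from which the E isomer 13 is separated by chromatography.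

**Further compounds**
F1 | step 8 | (E)-1-[3,4-bis(benzyloxy)phenyl]-3-[(2R,3S)-penta-O-benzylcatechin-8-yl]prop-2-en-1-one | O=C(/C=C/c1c(OCc2ccccc2)cc(OCc2ccccc2)c2c1O[C@H](c1ccc(OCc3ccccc3)c(OCc3ccccc3)c1)[C@@H](OCc1ccccc1)C2)c1ccc(OCc2ccccc2)c(OCc2ccccc2)c1
F2 | step 8 | (4S)-2-[3,4-bis(benzyloxy)phenyl]-7,8-(diphenylmethylenedioxy)-4-[(2R,3S)-penta-O-benzylcatechin-8-yl]-4H-chromene | C(c1ccccc1)Oc1ccc(C2Oc3c(ccc4OC(c5ccccc5)(c5ccccc5)Oc34)[C@@H](c6c(OCc7ccccc7)cc(OCc7ccccc7)c7c6O[C@H](c6ccc(OCc8ccccc8)c(OCc8ccccc8)c6)[C@@H](OCc6ccccc6)C7)C=2)cc1OCc1ccccc1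
F3 | step 2 | 4-{[3,4-bis(benzyloxy)benzyl]oxy}-2,2-diphenyl-1,3-benzodioxole | C(c1ccccc1)Oc1ccc(COc2cccc3OC(c4ccccc4)(c4ccccc4)Oc23)cc1OCc1ccccc1
F4 | step 7 | (2R,3S)-8-(2-methoxyvinyl)-penta-O-benzylcatechin (E/Z mixture) | COC=Cc1c(OCc2ccccc2)cc(OCc2ccccc2)c2c1O[C@H](c1ccc(OCc3ccccc3)c(OCc3ccccc3)c1)[C@@H](OCc1ccccc1)C2
F5 | step 7 | [(2R,3S)-penta-O-benzylcatechin-8-yl]acetaldehyde | O=CCc1c(OCc2ccccc2)cc(OCc2ccccc2)c2c1O[C@H](c1ccc(OCc3ccccc3)c(OCc3ccccc3)c1)[C@@H](OCc1ccccc1)C2
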